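**Retrosynthetic overview**
- The target is epicatechin-(4β→8)-epifisetinidol-(4β→8)-catechin; the last step is a global hydrogenolysis (13 O-benzyl groups, 3 C–Br) of a protected trimer.
- The lower interflavan bond (middle C4 to lower C8) comes from a thiophile-triggered Friedel–Crafts reaction of a 4-arylthio dimer with tetra-O-benzylcatechin.
- The upper interflavan bond (upper C4 to middle C8) comes from a Lewis-acid Friedel–Crafts reaction of a 6,8-dibromo-capped 4-alkoxy-epicatechin (made from (+)-catechin by C3 inversion and DDQ oxidation) with a middle unit whose C6 is blocked by Br and whose C4 is masked as a thioether.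
- The middle unit gets its 3α-oxygen and 4β-sulfur from a flav-3-ene by bromohydrin formation, closure to the α-epoxide and thiolate opening; the flav-3-ene comes from a (2S)-flavanone.
- Ring order: the pyranone ring of the middle unit is the only ring built, closed by a catalytic asymmetric intramolecular oxa-Michael addition of a phenol to an alkylidene β-ketoester; all other rings come from (+)-catechin.

Assumption and conventions: (+)-catechin, 3,4-dihydroxybenzaldehyde and methyl 5-bromo-2,4-dihydroxybenzoate are bought; flavan numbering is used; α is the face of ring C that carries the C2 aryl group and β the opposite face; Mes/mesityl = 2,4,6-trimethylphenyl; epifisetinidol = (2R,3R)-2,3-cis-3',4',7-trihydroxyflavan-3-ol.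

**Route**

Step 1
Reactants: 1 (+)-catechin
Product: 2 5,7,3',4'-tetra-O-benzyl-(+)-catechin
Conditions: BnBr (4.4 equiv), K2CO3, DMF, 0 °C → rt
Reagents that add atoms: benzyl bromide, BrCc1ccccc1
Why: Williamson etherification with a carbonate base alkylates only the four phenols and leaves the secondary 3-OH and both stereocentres untouched.

Step 2
Reactants: 2 5,7,3',4'-tetra-O-benzyl-(+)-catechin
Product: 3 (2R)-5,7-bis(benzyloxy)-2-[3,4-bis(benzyloxy)phenyl]chroman-3-one
Conditions: Dess–Martin periodinane, CH2Cl2, rt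
Reagents that add atoms: none
Why: Dess–Martin oxidation of the secondary alcohol runs under neutral conditions, so the C2 centre next to the new ketone is not epimerised.

Step 3
Reactants: 3 (2R)-5,7-bis(benzyloxy)-2-[3,4-bis(benzyloxy)phenyl]chroman-3-one
Product: 4 5,7,3',4'-tetra-O-benzyl-(−)-epicatechin
Conditions: LiBH(s-Bu)3 (L-Selectride), THF, −78 °C; H2O
Reagents that add atoms: none
Why: Substrate-controlled hydride reduction in which the bulky borohydride attacks the β face, opposite the 2α-aryl group, and so sets the 3α-OH (2,3-cis, 3R).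

Step 4
Reactants: 4 5,7,3',4'-tetra-O-benzyl-(−)-epicatechin
Product: 5 3,5,7,3',4'-penta-O-benzyl-(−)-epicatechin
Conditions: NaH, BnBr, Bu4NI (cat.), DMF, 0 °C → rt
Reagents that add atoms: benzyl bromide, BrCc1ccccc1
Why: Williamson etherification of the secondary alkoxide removes the only O–H nucleophile of the future electrophile and needs no separate deprotection later.

Step 5
Reactants: 5 3,5,7,3',4'-penta-O-benzyl-(−)-epicatechin
Product: 6 3,5,7,3',4'-penta-O-benzyl-4β-(2-ethoxyethoxy)epicatechin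
Conditions: DDQ (2 equiv), 2-ethoxyethanol (5 equiv), CH2Cl2, rt
Reagents that add atoms: 2-ethoxyethanol, CCOCCO
Why: DDQ benzylic oxidation abstracts hydride from C4 to give a cation stabilised by the 5,7-dialkoxy ring A, which the alcohol traps trans to the 3α-benzyloxy group (4β).

Step 6
Reactants: 6 3,5,7,3',4'-penta-O-benzyl-4β-(2-ethoxyethoxy)epicatechin
Product: 7 6,8-dibromo-3,5,7,3',4'-penta-O-benzyl-4β-(2-ethoxyethoxy)epicatechin
Conditions: NBS (2.1 equiv), CH2Cl2, −20 °C → rt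
Reagents that add atoms: N-bromosuccinimide, O=C1CCC(=O)N1Br
Why: Electrophilic aromatic bromination takes the two free positions of the phloroglucinol-type ring A well before ring B reacts, so the electrophile can no longer condense with itself.

Step 7
Reactants: 8 3,4-dihydroxybenzaldehyde
Product: 9 3,4-bis(benzyloxy)benzaldehyde
Conditions: BnBr (2.2 equiv), K2CO3, DMF, 60 °C
Reagents that add atoms: benzyl bromide, BrCc1ccccc1
Why: Williamson etherification of both phenols gives the ring-B aldehyde in the same protecting-group pattern as the catechin units.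

Step 8
Reactants: 10 methyl 5-bromo-2,4-dihydroxybenzoate
Product: 11 methyl 4-(benzyloxy)-5-bromo-2-hydroxybenzoate
Conditions: BnBr (1.05 equiv), K2CO3, acetone, reflux
Reagents that add atoms: benzyl bromide, BrCc1ccccc1
Why: Regioselective Williamson etherification, because the 2-OH is hydrogen-bonded to the ester carbonyl and only the more acidic, free 4-OH is alkylated.

Step 9
Reactants: 11 methyl 4-(benzyloxy)-5-bromo-2-hydroxybenzoate
Product: 12 tert-butyl 3-[4-(benzyloxy)-5-bromo-2-hydroxyphenyl]-3-oxopropanoate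
Conditions: tert-butyl acetate and LiN(SiMe3)2 (3.5 equiv each), THF, −78 → 0 °C; 1 M HCl
Reagents that add atoms: tert-butyl acetate, CC(=O)OC(C)(C)C
Why: Crossed Claisen condensation of the pre-formed lithium ester enolate with the methyl ester, the excess base covering the phenol and the acidic β-ketoester product, while the amide base does not touch the aryl bromide.

Step 10
Reactants: 12 tert-butyl 3-[4-(benzyloxy)-5-bromo-2-hydroxyphenyl]-3-oxopropanoate; 9 3,4-bis(benzyloxy)benzaldehyde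
Product: 13 tert-butyl 2-[4-(benzyloxy)-5-bromo-2-hydroxybenzoyl]-3-[3,4-bis(benzyloxy)phenyl]prop-2-enoate (E/Z mixture)
Conditions: piperidine (20 mol %), AcOH (20 mol %), 4 Å MS, toluene, rt
Reagents that add atoms: none
Why: Knoevenagel condensation of the active methylene with the aldehyde gives the doubly activated Michael acceptor, and both alkene isomers converge in the next step.

Step 11
Reactants: 13 tert-butyl 2-[4-(benzyloxy)-5-bromo-2-hydroxybenzoyl]-3-[3,4-bis(benzyloxy)phenyl]prop-2-enoate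
Product: 15 (2S)-7-(benzyloxy)-2-[3,4-bis(benzyloxy)phenyl]-6-bromochroman-4-one, via trans-tert-butyl 4-oxoflavan-3-carboxylate 14 (not isolated)
Conditions: 9-amino-9-deoxy-epi-quinidine- or 9-amino-9-deoxy-epi-quinine-derived N-[3,5-bis(trifluoromethyl)phenyl]thiourea (10 mol %, whichever series gives 15), toluene, −25 °C; then p-TsOH·H2O, 80 °C; recrystallise
Reagents that add atoms: none
Why: Catalytic asymmetric intramolecular oxa-Michael addition (6-endo) in which the thiourea binds the β-ketoester and the quinuclidine guides the phenol to one face of the alkylidene, setting C2 (2α-aryl, 2S), after which acid cleaves the tert-butyl ester and the β-keto acid decarboxylates without touching C2. The two pseudo-enantiomeric catalysts give opposite enantiomers, so the sense is confirmed once by chiral HPLC/CD.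

Step 12
Reactants: 15 (2S)-7-(benzyloxy)-2-[3,4-bis(benzyloxy)phenyl]-6-bromochroman-4-one
Product: 16 (2S,4S)-7-(benzyloxy)-2-[3,4-bis(benzyloxy)phenyl]-6-bromochroman-4-ol
Conditions: NaBH4, THF/MeOH, 0 °C
Reagents that add atoms: none
Why: Borohydride reduction of the aryl ketone (axial attack, 2,4-cis alcohol) is faster than any base-induced ring opening, so C2 is kept, and the C4 configuration is lost again in the next step.

Step 13
Reactants: 16 (2S,4S)-7-(benzyloxy)-2-[3,4-bis(benzyloxy)phenyl]-6-bromochroman-4-ol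
Product: 17 (2S)-7-(benzyloxy)-2-[3,4-bis(benzyloxy)phenyl]-6-bromo-2H-chromene
Conditions: Burgess reagent, THF, 50 °C
Reagents that add atoms: none
Why: Burgess dehydration (syn elimination of the sulfamate ester) forms the flav-3-ene under neutral conditions, avoiding acid that could ionise the allylic C2–O bond and racemise C2.

Step 14
Reactants: 17 (2S)-7-(benzyloxy)-2-[3,4-bis(benzyloxy)phenyl]-6-bromo-2H-chromene
Product: 18 7-(benzyloxy)-2-[3,4-bis(benzyloxy)phenyl]-3β,6-dibromochroman-4α-ol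
Conditions: NBS (1.05 equiv), THF/H2O (4:1), 0 °C
Reagents that add atoms: N-bromosuccinimide, O=C1CCC(=O)N1Br; water, O
Why: Bromohydrin formation in which bromine adds to C3 from the β face, anti to the 2α-aryl group, and water captures the 4-alkoxybenzylic C4 position anti to bromine (3β-Br, 4α-OH), the electron-rich styrene-type alkene reacting much faster than either arene.

Step 15
Reactants: 18 7-(benzyloxy)-2-[3,4-bis(benzyloxy)phenyl]-3β,6-dibromochroman-4α-ol
Product: 20 7-(benzyloxy)-2-[3,4-bis(benzyloxy)phenyl]-6-bromo-4β-(mesitylsulfanyl)chroman-3α-ol, via 3α,4α-epoxyflavan 19 (not isolated)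
Conditions: K2CO3, DMF, 0 °C; then 2,4,6-Me3C6H2SH, rt
Reagents that add atoms: 2,4,6-trimethylbenzenethiol, Cc1cc(C)c(S)c(C)c1
Why: Intramolecular Williamson closure with inversion at C3 places the epoxide oxygen on the α face (cis to the aryl group), and SN2 opening by the thiolate at the benzylic C4 with inversion gives the 3α-OH/4β-S pattern (2,3-cis-3,4-trans).

Step 16
Reactants: 20 7-(benzyloxy)-2-[3,4-bis(benzyloxy)phenyl]-6-bromo-4β-(mesitylsulfanyl)chroman-3α-ol
Product: 21 3α,7-bis(benzyloxy)-2-[3,4-bis(benzyloxy)phenyl]-6-bromo-4β-(mesitylsulfanyl)chroman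
Conditions: NaH, BnBr, Bu4NI (cat.), THF/DMF, 0 °C → rt
Reagents that add atoms: benzyl bromide, BrCc1ccccc1
Why: Williamson etherification caps the 3-OH so that carbon C8 is the only nucleophilic site offered to the cation in the next step, and the aryl sulfide is inert to these conditions.

Step 17
Reactants: 7 6,8-dibromo-3,5,7,3',4'-penta-O-benzyl-4β-(2-ethoxyethoxy)epicatechin (1.5 equiv); 21 3α,7-bis(benzyloxy)-2-[3,4-bis(benzyloxy)phenyl]-6-bromo-4β-(mesitylsulfanyl)chroman
Product: 22 [6,8-dibromo-penta-O-benzylepicatechin]-(4β→8)-[3,7,3',4'-tetra-O-benzyl-6-bromo-4β-(mesitylsulfanyl)epifisetinidol]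
Conditions: Me3SiOTf (0.3 equiv), 4 Å MS, CH2Cl2, −40 → −10 °C
Reagents that add atoms: none
Why: Friedel–Crafts (SN1) alkylation in which the hard Lewis acid ionises only the 4-ether of 7 (the C4–S bond of 21 stays intact), the cation cannot attack its own fully substituted ring A, C8 is the only activated free position of 21 (C6 carries Br), and attack anti to the 3α-benzyloxy and 2α-aryl groups sets the upper 4β (4S) centre.

Step 18
Reactants: 22 [6,8-dibromo-penta-O-benzylepicatechin]-(4β→8)-[3,7,3',4'-tetra-O-benzyl-6-bromo-4β-(mesitylsulfanyl)epifisetinidol]; 2 5,7,3',4'-tetra-O-benzyl-(+)-catechin (3 equiv)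
Product: 23 [6,8-dibromo-penta-O-benzylepicatechin]-(4β→8)-[3,7,3',4'-tetra-O-benzyl-6-bromoepifisetinidol]-(4β→8)-[5,7,3',4'-tetra-O-benzylcatechin]
Conditions: AgOSO2CF3 (silver triflate, 2 equiv), 4 Å MS, CH2Cl2, −40 → 0 °C, dark; aq. NaHCO3
Reagents that add atoms: none
Why: Thiophilic activation of the benzylic sulfide by the silver salt gives the 4-alkoxybenzylic C4 cation of the middle unit, which undergoes Friedel–Crafts attack by the most nucleophilic carbon present, C8 of the catechin ring A, anti to the 3α-benzyloxy and 2α-aryl groups (middle 4β, 4R), the excess of 2 suppressing further reaction of the product.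

Step 19
Reactants: 23 [6,8-dibromo-penta-O-benzylepicatechin]-(4β→8)-[3,7,3',4'-tetra-O-benzyl-6-bromoepifisetinidol]-(4β→8)-[5,7,3',4'-tetra-O-benzylcatechin]
Product: 24 epicatechin-(4β→8)-epifisetinidol-(4β→8)-catechin (CNP0270097.1)
Conditions: H2 (1 atm), Pd(OH)2/C, NaOAc, THF/MeOH/H2O, rt
Reagents that add atoms: none
Why: Catalytic hydrogenolysis cleaves all thirteen benzyl ethers and the three aryl C–Br bonds in one operation, with acetate buffering the HBr so that the acid-labile interflavan bonds and all eight stereocentres survive.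

**Compound list**

1 | (+)-catechin, (2R,3S)-2-(3,4-dihydroxyphenyl)chroman-3,5,7-triol (2α-aryl, 3β-OH) | Oc1cc(O)c2c(c1)O[C@H](c1ccc(O)c(O)c1)[C@@H](O)C2 | starting material
2 | 5,7,3',4'-tetra-O-benzyl-(+)-catechin, (2R,3S), free 3β-OH | c1ccccc1COc1cc(OCc2ccccc2)c2c(c1)O[C@H](c1ccc(OCc3ccccc3)c(OCc3ccccc3)c1)[C@@H](O)C2 | intermediate
3 | (2R)-5,7-bis(benzyloxy)-2-[3,4-bis(benzyloxy)phenyl]chroman-3-one | c1ccccc1COc1cc(OCc2ccccc2)c2c(c1)O[C@H](c1ccc(OCc3ccccc3)c(OCc3ccccc3)c1)C(=O)C2 | intermediate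
4 | 5,7,3',4'-tetra-O-benzyl-(−)-epicatechin, (2R,3R) (2α-aryl, 3α-OH, 2,3-cis) | c1ccccc1COc1cc(OCc2ccccc2)c2c(c1)O[C@H](c1ccc(OCc3ccccc3)c(OCc3ccccc3)c1)[C@H](O)C2 | intermediate
5 | 3,5,7,3',4'-penta-O-benzyl-(−)-epicatechin, (2R,3R) | c1ccccc1COc1cc(OCc2ccccc2)c2c(c1)O[C@H](c1ccc(OCc3ccccc3)c(OCc3ccccc3)c1)[C@H](OCc1ccccc1)C2 | intermediate
6 | 3,5,7,3',4'-penta-O-benzyl-4β-(2-ethoxyethoxy)epicatechin (2α-aryl, 3α-OBn, 4β-OR; 2,3-cis-3,4-trans) | c1ccccc1COc1cc(OCc2ccccc2)c2c(c1)O[C@H](c1ccc(OCc3ccccc3)c(OCc3ccccc3)c1)[C@H](OCc1ccccc1)[C@H]2OCCOCC | intermediate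
7 | 6,8-dibromo-3,5,7,3',4'-penta-O-benzyl-4β-(2-ethoxyethoxy)epicatechin (2α-aryl, 3α-OBn, 4β-OR) | c1ccccc1COc1c(Br)c(OCc2ccccc2)c2c(c1Br)O[C@H](c1ccc(OCc3ccccc3)c(OCc3ccccc3)c1)[C@H](OCc1ccccc1)[C@H]2OCCOCC | intermediate
8 | 3,4-dihydroxybenzaldehyde | O=Cc1ccc(O)c(O)c1 | starting material
9 | 3,4-bis(benzyloxy)benzaldehyde | O=Cc1ccc(OCc2ccccc2)c(OCc2ccccc2)c1 | intermediate
10 | methyl 5-bromo-2,4-dihydroxybenzoate | COC(=O)c1cc(Br)c(O)cc1O | starting material
11 | methyl 4-(benzyloxy)-5-bromo-2-hydroxybenzoate | COC(=O)c1cc(Br)c(OCc2ccccc2)cc1O | intermediate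
12 | tert-butyl 3-[4-(benzyloxy)-5-bromo-2-hydroxyphenyl]-3-oxopropanoate | CC(C)(C)OC(=O)CC(=O)c1cc(Br)c(OCc2ccccc2)cc1O | intermediate
13 | tert-butyl 2-[4-(benzyloxy)-5-bromo-2-hydroxybenzoyl]-3-[3,4-bis(benzyloxy)phenyl]prop-2-enoate (E/Z mixture, no stereocentre) | CC(C)(C)OC(=O)C(=Cc1ccc(OCc2ccccc2)c(OCc2ccccc2)c1)C(=O)c1cc(Br)c(OCc2ccccc2)cc1O | intermediate
14 | tert-butyl 7-(benzyloxy)-2-[3,4-bis(benzyloxy)phenyl]-6-bromo-4-oxochroman-3-carboxylate (2α-aryl, 3β-ester, 2,3-trans; in equilibrium with its enol) | c1ccccc1COc1c(Br)cc2c(c1)O[C@H](c1ccc(OCc3ccccc3)c(OCc3ccccc3)c1)[C@@H](C(=O)OC(C)(C)C)C2=O | intermediate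
15 | (2S)-7-(benzyloxy)-2-[3,4-bis(benzyloxy)phenyl]-6-bromochroman-4-one (2α-aryl) | c1ccccc1COc1c(Br)cc2c(c1)O[C@H](c1ccc(OCc3ccccc3)c(OCc3ccccc3)c1)CC2=O | intermediate
16 | (2S,4S)-7-(benzyloxy)-2-[3,4-bis(benzyloxy)phenyl]-6-bromochroman-4-ol (2α-aryl, 4α-OH, 2,4-cis) | c1ccccc1COc1c(Br)cc2c(c1)O[C@H](c1ccc(OCc3ccccc3)c(OCc3ccccc3)c1)C[C@@H]2O | intermediate
17 | (2S)-7-(benzyloxy)-2-[3,4-bis(benzyloxy)phenyl]-6-bromo-2H-chromene (2α-aryl) | c1ccccc1COc1c(Br)cc2c(c1)O[C@H](c1ccc(OCc3ccccc3)c(OCc3ccccc3)c1)C=C2 | intermediate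
18 | 7-(benzyloxy)-2-[3,4-bis(benzyloxy)phenyl]-3β,6-dibromochroman-4α-ol (2α-aryl; 2,3-trans-3,4-trans) | c1ccccc1COc1c(Br)cc2c(c1)O[C@H](c1ccc(OCc3ccccc3)c(OCc3ccccc3)c1)[C@@H](Br)[C@@H]2O | intermediate
19 | 7-(benzyloxy)-2-[3,4-bis(benzyloxy)phenyl]-6-bromo-3α,4α-epoxychroman (epoxide oxygen on the face of the 2-aryl group) | c1ccccc1COc1c(Br)cc2c(c1)O[C@H](c1ccc(OCc3ccccc3)c(OCc3ccccc3)c1)[C@@H]1O[C@H]21 | intermediate
20 | 7-(benzyloxy)-2-[3,4-bis(benzyloxy)phenyl]-6-bromo-4β-(mesitylsulfanyl)chroman-3α-ol (2α-aryl; 2,3-cis-3,4-trans) | c1ccccc1COc1c(Br)cc2c(c1)O[C@H](c1ccc(OCc3ccccc3)c(OCc3ccccc3)c1)[C@H](O)[C@H]2Sc1c(C)cc(C)cc1C | intermediate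
21 | 3α,7-bis(benzyloxy)-2-[3,4-bis(benzyloxy)phenyl]-6-bromo-4β-(mesitylsulfanyl)chroman (2α-aryl; 2,3-cis-3,4-trans) | c1ccccc1COc1c(Br)cc2c(c1)O[C@H](c1ccc(OCc3ccccc3)c(OCc3ccccc3)c1)[C@H](OCc1ccccc1)[C@H]2Sc1c(C)cc(C)cc1C | intermediate
22 | [6,8-dibromo-3,5,7,3',4'-penta-O-benzylepicatechin]-(4β→8)-[3,7,3',4'-tetra-O-benzyl-6-bromo-4β-(mesitylsulfanyl)epifisetinidol] | c1ccccc1COc1c(Br)c(OCc2ccccc2)c2c(c1Br)O[C@H](c1ccc(OCc3ccccc3)c(OCc3ccccc3)c1)[C@H](OCc1ccccc1)[C@H]2c1c(OCc2ccccc2)c(Br)cc2c1O[C@H](c1ccc(OCc3ccccc3)c(OCc3ccccc3)c1)[C@H](OCc1ccccc1)[C@H]2Sc1c(C)cc(C)cc1C | intermediate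
23 | [6,8-dibromo-3,5,7,3',4'-penta-O-benzylepicatechin]-(4β→8)-[3,7,3',4'-tetra-O-benzyl-6-bromoepifisetinidol]-(4β→8)-[5,7,3',4'-tetra-O-benzylcatechin] | c1ccccc1COc1c(Br)c(OCc2ccccc2)c2c(c1Br)O[C@H](c1ccc(OCc3ccccc3)c(OCc3ccccc3)c1)[C@H](OCc1ccccc1)[C@H]2c1c(OCc2ccccc2)c(Br)cc2c1O[C@H](c1ccc(OCc3ccccc3)c(OCc3ccccc3)c1)[C@H](OCc1ccccc1)[C@H]2c1c(OCc2ccccc2)cc(OCc2ccccc2)c2c1O[C@H](c1ccc(OCc3ccccc3)c(OCc3ccccc3)c1)[C@@H](O)C2 | intermediate
24 | epicatechin-(4β→8)-epifisetinidol-(4β→8)-catechin, CNP0270097.1 (upper and middle units 2R,3R,4R; lower unit 2R,3S) | Oc1cc(O)c2c(c1)O[C@H](c1ccc(O)c(O)c1)[C@H](O)[C@H]2c1c(O)ccc2c1O[C@H](c1ccc(O)c(O)c1)[C@H](O)[C@H]2c1c(O)cc(O)c2c1O[C@H](c1ccc(O)c(O)c1)[C@@H](O)C2 | target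

**Totals**

Total step count: 19.
Longest linear sequence: 12 steps (steps 8–19, from 10 to 24), which is 63 % of the total. The catechin branch (steps 1–6) and the aldehyde branch (step 7) join it at steps 17, 18 and 10.

**Steps most likely to fail, with fallbacks**

First, step 17. C8 of 21 lies between two oxygen substituents and is deactivated by the meta bromine, so it is a far weaker nucleophile than a catechin ring A. The cation from 7 may then be consumed by ring B positions or by elimination before it is trapped at C8. The fallback sets out from 21 and reverses the order of the two unions, so that the slow alkylation is run last, on a nucleophile without a latent leaving group and with the cheap electrophile in large excess. Coupling of 21 with 2 under the silver triflate conditions of step 18 gives the middle–lower dimer [3,7,3',4'-tetra-O-benzyl-6-bromoepifisetinidol]-(4β→8)-[5,7,3',4'-tetra-O-benzylcatechin] F1. NBS (1.0 equiv, CH2Cl2, −78 → −20 °C) then brominates the only phloroglucinol-type position left, C6 of the catechin unit, to give the 6-bromo-capped dimer F2. Alkylation of F2 with 7 (3 equiv, BF3·OEt2, CH2Cl2, −20 → 0 °C) can now only occur at C8 of the middle unit and gives the tetrabromo protected trimer F3. Hydrogenolysis of F3 under the conditions of step 19 comes back to the route at 24.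

Second, step 18. A silver salt may be too weak a thiophile for the hindered mesityl sulfide on the less stabilised 5-deoxy cation, and halonium thiophiles cannot be used while the very electron-rich 2 is present. The fallback sets out from 22 and separates sulfur removal from C–C bond formation. NBS (1.1 equiv) in acetone/H2O at −20 °C hydrolyses the sulfide to the 4β-hydroxy dimer [6,8-dibromo-penta-O-benzylepicatechin]-(4β→8)-[3,7,3',4'-tetra-O-benzyl-6-bromoepifisetinidol-4β-ol] F4; no activated ring-A position of 22 is free, so ring bromination is not a concern. F4 is then ionised with Me3SiOTf (cat., CH2Cl2, −40 °C) in the presence of 2 (3 equiv), the classical flavan-4-ol condensation, which comes back to the route at 23.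

Third, step 11. The enantioselectivity of the organocatalytic oxa-Michael closure on this bromo-substituted, electron-rich substrate may be insufficient, and premature racemic cyclisation during step 10 would erode it further. The fallback sets out from 13 and replaces asymmetric catalysis by resolution. DBU (10 mol %, toluene, rt) followed by p-TsOH at 80 °C gives the racemic flavanone rac-7-(benzyloxy)-2-[3,4-bis(benzyloxy)phenyl]-6-bromochroman-4-one F5. Kinetic resolution by Noyori-type asymmetric transfer hydrogenation with RuCl[(S,S)-TsDPEN](p-cymene) in HCO2H/Et3N (5:2) at rt, stopped near 50 % conversion, reduces the (2S) ketone to the (4S) cis alcohol and so comes back to the route at 16. It leaves the (2R)-flavanone F6, which is racemised with base through reversible ring opening to the chalcone and recycled.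

**Further compounds**

F1 | step 17 | [3,7,3',4'-tetra-O-benzyl-6-bromoepifisetinidol]-(4β→8)-[5,7,3',4'-tetra-O-benzylcatechin] | c1ccccc1COc1c(Br)cc2c(c1)O[C@H](c1ccc(OCc3ccccc3)c(OCc3ccccc3)c1)[C@H](OCc1ccccc1)[C@H]2c1c(OCc2ccccc2)cc(OCc2ccccc2)c2c1O[C@H](c1ccc(OCc3ccccc3)c(OCc3ccccc3)c1)[C@@H](O)C2
F2 | step 17 | [3,7,3',4'-tetra-O-benzyl-6-bromoepifisetinidol]-(4β→8)-[6-bromo-5,7,3',4'-tetra-O-benzylcatechin] | c1ccccc1COc1c(Br)cc2c(c1)O[C@H](c1ccc(OCc3ccccc3)c(OCc3ccccc3)c1)[C@H](OCc1ccccc1)[C@H]2c1c(OCc2ccccc2)c(Br)c(OCc2ccccc2)c2c1O[C@H](c1ccc(OCc3ccccc3)c(OCc3ccccc3)c1)[C@@H](O)C2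
F3 | step 17 | [6,8-dibromo-penta-O-benzylepicatechin]-(4β→8)-[3,7,3',4'-tetra-O-benzyl-6-bromoepifisetinidol]-(4β→8)-[6-bromo-5,7,3',4'-tetra-O-benzylcatechin] | c1ccccc1COc1c(Br)c(OCc2ccccc2)c2c(c1Br)O[C@H](c1ccc(OCc3ccccc3)c(OCc3ccccc3)c1)[C@H](OCc1ccccc1)[C@H]2c1c(OCc2ccccc2)c(Br)cc2c1O[C@H](c1ccc(OCc3ccccc3)c(OCc3ccccc3)c1)[C@H](OCc1ccccc1)[C@H]2c1c(OCc2ccccc2)c(Br)c(OCc2ccccc2)c2c1O[C@H](c1ccc(OCc3ccccc3)c(OCc3ccccc3)c1)[C@@H](O)C2
F4 | step 18 | [6,8-dibromo-penta-O-benzylepicatechin]-(4β→8)-[3,7,3',4'-tetra-O-benzyl-6-bromoepifisetinidol-4β-ol] | c1ccccc1COc1c(Br)c(OCc2ccccc2)c2c(c1Br)O[C@H](c1ccc(OCc3ccccc3)c(OCc3ccccc3)c1)[C@H](OCc1ccccc1)[C@H]2c1c(OCc2ccccc2)c(Br)cc2c1O[C@H](c1ccc(OCc3ccccc3)c(OCc3ccccc3)c1)[C@H](OCc1ccccc1)[C@H]2O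
F5 | step 11 | rac-7-(benzyloxy)-2-[3,4-bis(benzyloxy)phenyl]-6-bromochroman-4-one | c1ccccc1COc1c(Br)cc2c(c1)OC(c1ccc(OCc3ccccc3)c(OCc3ccccc3)c1)CC2=O
F6 | step 11 | (2R)-7-(benzyloxy)-2-[3,4-bis(benzyloxy)phenyl]-6-bromochroman-4-one | c1ccccc1COc1c(Br)cc2c(c1)O[C@@H](c1ccc(OCc3ccccc3)c(OCc3ccccc3)c1)CC2=O
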